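**Retrosynthetic overview**

1. The strategy rests on the tetrasubstituted C5=C6 (and C5'=C6') ring alkene flanked by the quaternary gem-dimethyl C1 and the C2 stereocentre. α-Campholenic aldehyde already holds C1 with both methyls, C2 with its configuration and two arm carbons, C3, C4, C6 and C7 in a cyclopentene.
2. C50 is cut at C11=C12 and C11'=C12' (two Wittig reactions) into the ring A C15 phosphonium salt, the C10 trienedial and the ring B C15 phosphonium salt.
3. Each C15 salt comes from a C11 dimethyl acetal. The arms are finished after ring closure from a CH2CH2OTBS arm: prenyl by arm aldehyde plus isopropylidene ylide, the bis(hydroxymethyl)vinyl arm by arm ylide plus a bis(silyloxy)acetone.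
4. Each ring comes from an acyclic 1,6-diketone by reductive C5–C6 carbonyl coupling. The diketone comes from Claisen–Schmidt condensation of the C7 methyl ketone with a C8–C11 enal acetal and from a two-carbon Wittig homologation of the C4 aldehyde with one batch of an α-ethoxyethylidene ylide, both carbonyls arising by ozonolysis of silylated campholenyl alcohol.
5. Ring order: ring A (step 10, from the R aldehyde), then ring B (step 24, same chemistry on the S aldehyde), both before chain assembly.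

Key step: step 10

Assumption: both enantiomers of α-campholenic aldehyde (each the ZnBr2 rearrangement product of one α-pinene oxide enantiomer) and the C10 dialdehyde 24 are purchased; the configuration at C2 and C2' rests on the enantiomeric purity of the two aldehydes. The two ring series are run side by side as far as the keto aldehydes 11 and 31, so that the single cold batch of ylide 12 from step 6 is divided between steps 7 and 21. OTBS = tert-butyldimethylsilyloxy, OTBDPS = tert-butyldiphenylsilyloxy; C-numbers are carotenoid numbers.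

**Reagent building blocks**

Step 1
Reactants: 1 2,2-dimethoxyacetaldehyde; 2 2-(triphenylphosphoranylidene)propanal
Product: 3 (2E)-4,4-dimethoxy-2-methylbut-2-enal
Conditions: 1 (60 wt% in water, slight excess), CH2Cl2, rt
Reagents that add atoms: none
Why: Wittig olefination with the formyl-stabilised ylide should give the E enal, since the glyoxal monoacetal is far more electrophilic than the α-branched product enal.

Step 2
Reactants: 4 triphenylphosphine; 5 1-chloro-1-ethoxyethane
Product: 6 (1-ethoxyethyl)triphenylphosphonium chloride (racemic)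
Conditions: toluene, 0 °C → rt, moisture excluded
Reagents that add atoms: none
Why: Quaternisation of the phosphine by the ionisable α-chloro ether, the reaction type that gives (methoxymethyl)triphenylphosphonium chloride, should precipitate the salt.

**Ring A series (from the R aldehyde)**

Step 3
Reactants: 7 (R)-α-campholenic aldehyde
Product: 8 2-[(1R)-2,2,3-trimethylcyclopent-3-en-1-yl]ethanol
Conditions: NaBH4, MeOH, 0 °C
Reagents that add atoms: none
Why: Borohydride reduction of the aldehyde leaves the ring alkene and the β-stereocentre untouched.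

Step 4
Reactants: 8 2-[(1R)-2,2,3-trimethylcyclopent-3-en-1-yl]ethanol
Product: 9 tert-butyldimethyl{2-[(1R)-2,2,3-trimethylcyclopent-3-en-1-yl]ethoxy}silane
Conditions: TBSCl, imidazole, DMF, rt
Reagents that add atoms: tert-butyldimethylsilyl chloride, CC(C)(C)[Si](C)(C)Cl
Why: Imidazole-promoted silylation of the primary alcohol masks the arm against ozone, ylides, base and low-valent titanium.

Step 5
Reactants: 9 tert-butyldimethyl{2-[(1R)-2,2,3-trimethylcyclopent-3-en-1-yl]ethoxy}silane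
Product: 11 (3S)-3-[2-(OTBS)ethyl]-4,4-dimethyl-5-oxohexanal, via ozonide 10 (not isolated)
Conditions: O3, CH2Cl2, −78 °C; then PPh3, −78 °C → rt
Reagents that add atoms: ozone, [O-][O+]=O
Why: Ozonolysis with reductive work-up cleaves the only C=C to the C4 aldehyde and the C6 methyl ketone (C7 is its methyl), and the stereocentre is α to neither carbonyl.

Step 6
Reactants: 6 (1-ethoxyethyl)triphenylphosphonium chloride
Product: 12 (1-ethoxyethylidene)triphenylphosphorane (cold THF solution, used at once)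
Conditions: KN(SiMe3)2, THF, −78 → −40 °C; one batch sized for both series, kept at −78 °C and divided between steps 7 and 21
Reagents that add atoms: none
Why: Deprotonation of the phosphonium salt at its α-carbon by the hindered amide base is the standard generation of α-alkoxyalkylidene ylides, as for the methoxymethylene ylide, and potassium chloride drops out.

Step 7
Reactants: 11 (3S)-3-[2-(OTBS)ethyl]-4,4-dimethyl-5-oxohexanal; 12 (1-ethoxyethylidene)triphenylphosphorane
Product: 13 (4R)-4-[2-(OTBS)ethyl]-7-ethoxy-3,3-dimethyloct-6-en-2-one (enol ether E/Z mixture)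
Conditions: 12 (1.3 equiv, first portion of the solution from step 6), 11 in THF added at −78 °C, then → 0 °C
Reagents that add atoms: none
Why: Wittig olefination with the α-alkoxyalkylidene ylide should take only the aldehyde, the ketone beside the quaternary carbon being too hindered, and installs C5 and its methyl as an enol ether (masked methyl ketone).

Step 8
Reactants: 13 (4R)-4-[2-(OTBS)ethyl]-7-ethoxy-3,3-dimethyloct-6-en-2-one; 3 (2E)-4,4-dimethoxy-2-methylbut-2-enal
Product: 14 (2E,4E,8R)-8-[2-(OTBS)ethyl]-11-ethoxy-1,1-dimethoxy-3,7,7-trimethyldodeca-2,4,10-trien-6-one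
Conditions: NaOH (0.3 equiv, aq), EtOH, 0 °C → rt
Reagents that add atoms: none
Why: Claisen–Schmidt aldol condensation is unambiguous because the ketone enolises only at the C7 methyl and the enal has no α-hydrogen, and dehydration should give the E C7=C8 bond; enol ether, acetal and silyl ether are base-stable.

Step 9
Reactants: 14 (2E,4E,8R)-8-[2-(OTBS)ethyl]-11-ethoxy-1,1-dimethoxy-3,7,7-trimethyldodeca-2,4,10-trien-6-one
Product: 15 (5R,8E,10E)-5-[2-(OTBS)ethyl]-12,12-dimethoxy-6,6,10-trimethyldodeca-8,10-diene-2,7-dione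
Conditions: oxalic acid (0.05 equiv), THF/H2O 4:1, 0 °C, stopped when 14 is consumed
Reagents that add atoms: water, O
Why: Acid-catalysed enol ether hydrolysis (rate-limiting C-protonation of a ketone-derived enol ether) should be far faster than ionisation of the acetal, whose oxocarbenium ion is destabilised by conjugation with the dienone.

Step 10
Reactants: 15 (5R,8E,10E)-5-[2-(OTBS)ethyl]-12,12-dimethoxy-6,6,10-trimethyldodeca-8,10-diene-2,7-dione
Product: 17 tert-butyl{2-[(1R)-3-[(1E,3E)-5,5-dimethoxy-3-methylpenta-1,3-dien-1-yl]-2,2,4-trimethylcyclohex-3-en-1-yl]ethoxy}dimethylsilane, via titanium pinacolate 16 (not isolated)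
Conditions: TiCl3(DME)1.5 (trivalent titanium), Zn–Cu couple, DME, reflux 2 h; then 15 by syringe pump over about 30 h (high dilution), reflux
Reagents that add atoms: none
Why: Low-valent titanium made from TiCl3(DME)1.5 and Zn–Cu couple transfers one electron to each carbonyl group, the two titanium-bound ketyl radicals combine at C5 and C6 to the pinacolate 16, and at reflux both C–O bonds break on the oxophilic metal to leave the C5=C6 double bond. The closest known reactions are the intramolecular McMurry coupling of 1,6-diketones to 1,2-dialkylcyclohexenes and the McMurry coupling of conjugated polyene carbonyl compounds. Ring A closes by reductive carbonyl–carbonyl coupling, the new C5–C6 bond completing a six-membered carbocycle from a chain that already holds C1 to C4. No stereocentre is created; C2 is β to C6 and γ to C5, cannot enolise, and is carried unchanged from 7. The step needs intramolecular coupling at the carbonyl carbon of the dienone: slow addition at high dilution suppresses intermolecular coupling, and only C6 gives a six-membered ring, whereas bonding through C8 or C10 would give an eight- or ten-membered one. The dimethyl acetal and the silyl ether have no reducible carbonyl and should pass under strictly anhydrous conditions.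

Step 11
Reactants: 17 ring A silyl ether (name as in step 10)
Product: 18 2-[(1R)-3-[(1E,3E)-5,5-dimethoxy-3-methylpenta-1,3-dien-1-yl]-2,2,4-trimethylcyclohex-3-en-1-yl]ethanol
Conditions: Bu4NF, THF, 0 °C → rt
Reagents that add atoms: none
Why: Fluoride desilylation frees the arm alcohol under basic conditions that the acetal tolerates.

Step 12
Reactants: 18 ring A arm alcohol
Product: 19 2-[(1R)-3-[(1E,3E)-5,5-dimethoxy-3-methylpenta-1,3-dien-1-yl]-2,2,4-trimethylcyclohex-3-en-1-yl]acetaldehyde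
Conditions: Dess–Martin periodinane, pyridine, CH2Cl2, 0 °C → rt
Reagents that add atoms: none
Why: Dess–Martin oxidation buffered with pyridine gives the aldehyde without acid that would open the acetal; C2 is β to the new carbonyl and cannot epimerise.

Step 13
Reactants: 19 ring A arm aldehyde
Product: 20 (4R)-2-[(1E,3E)-5,5-dimethoxy-3-methylpenta-1,3-dien-1-yl]-1,3,3-trimethyl-4-(3-methylbut-2-en-1-yl)cyclohex-1-ene
Conditions: isopropyltriphenylphosphonium iodide, n-BuLi, THF, 0 °C; then 19, −78 °C → rt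
Reagents that add atoms: isopropyltriphenylphosphonium iodide, CC(C)[P+](c1ccccc1)(c1ccccc1)c1ccccc1.[I-]
Why: Wittig olefination with the non-stabilised isopropylidene ylide builds the prenyl arm, and the new alkene has no geometry to control.

Step 14
Reactants: 20 ring A prenyl acetal
Product: 21 (2E,4E)-3-methyl-5-[(5R)-2,6,6-trimethyl-5-(3-methylbut-2-en-1-yl)cyclohex-1-en-1-yl]penta-2,4-dienal
Conditions: pyridinium p-toluenesulfonate (0.1 equiv), acetone/H2O 9:1, rt
Reagents that add atoms: water, O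
Why: Acid-catalysed acetal hydrolysis is now easy because the oxocarbenium ion is stabilised by the ring triene, and the mild acid should spare the prenyl alkene.

Step 15
Reactants: 21 ring A C15 aldehyde
Product: 22 (2E,4E)-3-methyl-5-[(5R)-2,6,6-trimethyl-5-(3-methylbut-2-en-1-yl)cyclohex-1-en-1-yl]penta-2,4-dien-1-ol
Conditions: NaBH4, MeOH/THF, 0 °C
Reagents that add atoms: none
Why: Borohydride 1,2-reduction of the conjugated aldehyde gives the C11 allylic alcohol.

Step 16
Reactants: 22 ring A C15 alcohol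
Product: 23 {(2E,4E)-3-methyl-5-[(5R)-2,6,6-trimethyl-5-(3-methylbut-2-en-1-yl)cyclohex-1-en-1-yl]penta-2,4-dien-1-yl}triphenylphosphonium bromide
Conditions: PPh3·HBr, MeOH, rt, dark
Reagents that add atoms: triphenylphosphine hydrobromide, Br.c1ccc(cc1)P(c1ccccc1)c1ccccc1
Why: Phosphonium salt formation from an allylic alcohol through its pentadienyl cation, the standard entry to retinoid C15 salts, should give the terminal E,E salt.

Step 17
Reactants: 23 ring A C15 phosphonium bromide; 24 (2E,4E,6E)-2,7-dimethylocta-2,4,6-trienedial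
Product: 26 (2E,4E,6E,8E,10E,12E)-2,7,11-trimethyl-13-[(5R)-2,6,6-trimethyl-5-(3-methylbut-2-en-1-yl)cyclohex-1-en-1-yl]trideca-2,4,6,8,10,12-hexaenal, via ylide 25 (not isolated)
Conditions: 24 (3 equiv), NaOMe added last, MeOH/CH2Cl2, 0 °C → rt, dark; then I2 (cat.), CH2Cl2, rt, daylight
Reagents that add atoms: none
Why: Wittig olefination with the dialdehyde in excess should stop at mono-condensation (C11=C12), and iodine-catalysed equilibration converts the Z isomer into the all-E C25 aldehyde.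

**Ring B series (from the S aldehyde)**

Step 18
Reactants: 27 (S)-α-campholenic aldehyde
Product: 28 2-[(1S)-2,2,3-trimethylcyclopent-3-en-1-yl]ethanol
Conditions: NaBH4, MeOH, 0 °C
Reagents that add atoms: none
Why: Borohydride reduction as in step 3, on the enantiomer.

Step 19
Reactants: 28 2-[(1S)-2,2,3-trimethylcyclopent-3-en-1-yl]ethanol
Product: 29 tert-butyldimethyl{2-[(1S)-2,2,3-trimethylcyclopent-3-en-1-yl]ethoxy}silane
Conditions: TBSCl, imidazole, DMF, rt
Reagents that add atoms: tert-butyldimethylsilyl chloride, CC(C)(C)[Si](C)(C)Cl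
Why: Silylation of the primary alcohol as in step 4.

Step 20
Reactants: 29 tert-butyldimethyl{2-[(1S)-2,2,3-trimethylcyclopent-3-en-1-yl]ethoxy}silane
Product: 31 (3R)-3-[2-(OTBS)ethyl]-4,4-dimethyl-5-oxohexanal, via ozonide 30 (not isolated)
Conditions: O3, CH2Cl2, −78 °C; then PPh3, −78 °C → rt
Reagents that add atoms: ozone, [O-][O+]=O
Why: Ozonolysis with reductive work-up as in step 5.

Step 21
Reactants: 31 (3R)-3-[2-(OTBS)ethyl]-4,4-dimethyl-5-oxohexanal; 12 (1-ethoxyethylidene)triphenylphosphorane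
Product: 32 (4S)-4-[2-(OTBS)ethyl]-7-ethoxy-3,3-dimethyloct-6-en-2-one (enol ether E/Z mixture)
Conditions: 12 (1.3 equiv, second portion of the solution from step 6), 31 in THF added at −78 °C, then → 0 °C
Reagents that add atoms: none
Why: Aldehyde-selective Wittig olefination with the α-alkoxyalkylidene ylide as in step 7.

Step 22
Reactants: 32 (4S)-4-[2-(OTBS)ethyl]-7-ethoxy-3,3-dimethyloct-6-en-2-one; 3 (2E)-4,4-dimethoxy-2-methylbut-2-enal
Product: 33 (2E,4E,8S)-8-[2-(OTBS)ethyl]-11-ethoxy-1,1-dimethoxy-3,7,7-trimethyldodeca-2,4,10-trien-6-one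
Conditions: NaOH (0.3 equiv, aq), EtOH, 0 °C → rt
Reagents that add atoms: none
Why: Claisen–Schmidt aldol condensation as in step 8.

Step 23
Reactants: 33 (2E,4E,8S)-8-[2-(OTBS)ethyl]-11-ethoxy-1,1-dimethoxy-3,7,7-trimethyldodeca-2,4,10-trien-6-one
Product: 34 (5S,8E,10E)-5-[2-(OTBS)ethyl]-12,12-dimethoxy-6,6,10-trimethyldodeca-8,10-diene-2,7-dione
Conditions: oxalic acid (0.05 equiv), THF/H2O 4:1, 0 °C, stopped when 33 is consumed
Reagents that add atoms: water, O
Why: Chemoselective acid-catalysed enol ether hydrolysis as in step 9.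

Step 24
Reactants: 34 (5S,8E,10E)-5-[2-(OTBS)ethyl]-12,12-dimethoxy-6,6,10-trimethyldodeca-8,10-diene-2,7-dione
Product: 36 tert-butyl{2-[(1S)-3-[(1E,3E)-5,5-dimethoxy-3-methylpenta-1,3-dien-1-yl]-2,2,4-trimethylcyclohex-3-en-1-yl]ethoxy}dimethylsilane, via titanium pinacolate 35 (not isolated)
Conditions: TiCl3(DME)1.5 (trivalent titanium), Zn–Cu couple, DME, reflux 2 h; then 34 by syringe pump over about 30 h (high dilution), reflux
Reagents that add atoms: none
Why: Intramolecular McMurry coupling as in step 10 closes ring B through the C5'–C6' bond, with C2' carried unchanged from 27.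

Step 25
Reactants: 36 ring B silyl ether
Product: 37 2-[(1S)-3-[(1E,3E)-5,5-dimethoxy-3-methylpenta-1,3-dien-1-yl]-2,2,4-trimethylcyclohex-3-en-1-yl]ethanol
Conditions: Bu4NF, THF, 0 °C → rt
Reagents that add atoms: none
Why: Fluoride desilylation as in step 11.

Step 26
Reactants: 37 ring B arm alcohol
Product: 38 (4S)-4-(2-iodoethyl)-2-[(1E,3E)-5,5-dimethoxy-3-methylpenta-1,3-dien-1-yl]-1,3,3-trimethylcyclohex-1-ene
Conditions: I2, PPh3, imidazole, CH2Cl2, 0 °C
Reagents that add atoms: iodine, II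
Why: Appel-type iodination of the primary alcohol proceeds under imidazole buffering, so the acetal should survive.

Step 27
Reactants: 38 ring B arm iodide; 4 triphenylphosphine
Product: 39 {2-[(1S)-3-[(1E,3E)-5,5-dimethoxy-3-methylpenta-1,3-dien-1-yl]-2,2,4-trimethylcyclohex-3-en-1-yl]ethyl}triphenylphosphonium iodide
Conditions: MeCN, 80 °C
Reagents that add atoms: none
Why: SN2 quaternisation of the phosphine by the unhindered primary iodide gives the arm phosphonium salt.

Step 28
Reactants: 40 1,3-dihydroxyacetone (from its commercial dimer)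
Product: 41 1,3-bis(tert-butyldiphenylsilyloxy)propan-2-one
Conditions: TBDPSCl, imidazole, DMF, rt
Reagents that add atoms: tert-butyldiphenylsilyl chloride, CC(C)(C)[Si](Cl)(c1ccccc1)c1ccccc1
Why: Bis-silylation of the two primary hydroxyls gives a ketone whose ethers will survive the later acetal hydrolysis and phosphonium salt formation.

Step 29
Reactants: 39 ring B arm phosphonium iodide; 41 1,3-bis(tert-butyldiphenylsilyloxy)propan-2-one
Product: 43 (4S)-4-{4-(OTBDPS)-3-[(OTBDPS)methyl]but-2-en-1-yl}-2-[(1E,3E)-5,5-dimethoxy-3-methylpenta-1,3-dien-1-yl]-1,3,3-trimethylcyclohex-1-ene, via ylide 42 (not isolated)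
Conditions: NaN(SiMe3)2, THF, −78 → 0 °C; then 41, 0 °C → rt
Reagents that add atoms: none
Why: Wittig olefination of the ketone with the non-stabilised arm ylide gives the trisubstituted alkene, which has no geometry because both new substituents are CH2OTBDPS.

Step 30
Reactants: 43 ring B bis-silyl acetal
Product: 44 (2E,4E)-5-[(5S)-5-{4-(OTBDPS)-3-[(OTBDPS)methyl]but-2-en-1-yl}-2,6,6-trimethylcyclohex-1-en-1-yl]-3-methylpenta-2,4-dienal
Conditions: pyridinium p-toluenesulfonate (0.1 equiv), acetone/H2O 9:1, rt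
Reagents that add atoms: water, O
Why: Acid-catalysed acetal hydrolysis as in step 14, which the acid-robust TBDPS ethers tolerate.

Step 31
Reactants: 44 ring B C15 aldehyde
Product: 45 (2E,4E)-5-[(5S)-5-{4-(OTBDPS)-3-[(OTBDPS)methyl]but-2-en-1-yl}-2,6,6-trimethylcyclohex-1-en-1-yl]-3-methylpenta-2,4-dien-1-ol
Conditions: NaBH4, MeOH/THF, 0 °C
Reagents that add atoms: none
Why: Borohydride 1,2-reduction as in step 15.

Step 32
Reactants: 45 ring B C15 alcohol
Product: 46 {(2E,4E)-5-[(5S)-5-{4-(OTBDPS)-3-[(OTBDPS)methyl]but-2-en-1-yl}-2,6,6-trimethylcyclohex-1-en-1-yl]-3-methylpenta-2,4-dien-1-yl}triphenylphosphonium bromide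
Conditions: PPh3·HBr, MeOH/CH2Cl2, rt, dark
Reagents that add atoms: triphenylphosphine hydrobromide, Br.c1ccc(cc1)P(c1ccccc1)c1ccccc1
Why: Allylic phosphonium salt formation as in step 16; only the trienyl alcohol ionises, while the silylated allylic oxygens stay protected.

**Union and deprotection**

Step 33
Reactants: 46 ring B C15 phosphonium bromide; 26 ring A C25 aldehyde
Product: 48 (2R,2'S,all-E)-2-(3-methylbut-2-en-1-yl)-2'-{4-(OTBDPS)-3-[(OTBDPS)methyl]but-2-en-1-yl}-β,β-carotene, via ylide 47 (not isolated)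
Conditions: NaOMe, MeOH/CH2Cl2, 0 °C → rt, dark, argon; then I2 (cat.), CH2Cl2, rt, daylight
Reagents that add atoms: none
Why: Wittig olefination joins C11' to C12' and completes the C50 skeleton, and iodine-catalysed equilibration should give the all-E polyene.

Step 34
Reactants: 48 C50 bis-silyl ether
Product: 49 (2R,2'S,all-E)-2-(3-methylbut-2-en-1-yl)-2'-[4-hydroxy-3-(hydroxymethyl)but-2-en-1-yl]-β,β-carotene (CNP0213288.1)
Conditions: Bu4NF, THF, 0 °C → rt, dark, argon
Reagents that add atoms: none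
Why: Fluoride desilylation of the two TBDPS ethers releases the allylic diol without acid or oxidant that would harm the polyene.

**Compound list**

1 | 2,2-dimethoxyacetaldehyde | COC(OC)C=O | starting material
2 | 2-(triphenylphosphoranylidene)propanal | CC(C=O)=P(c1ccccc1)(c1ccccc1)c1ccccc1 | starting material
3 | (2E)-4,4-dimethoxy-2-methylbut-2-enal | O=C/C(C)=C/C(OC)OC | intermediate
4 | triphenylphosphine | c1ccc(cc1)P(c1ccccc1)c1ccccc1 | starting material
5 | 1-chloro-1-ethoxyethane | CCOC(C)Cl | starting material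
6 | (1-ethoxyethyl)triphenylphosphonium chloride | CCOC(C)[P+](c1ccccc1)(c1ccccc1)c1ccccc1.[Cl-] | intermediate
7 | (R)-α-campholenic aldehyde, 2-[(1R)-2,2,3-trimethylcyclopent-3-en-1-yl]acetaldehyde | O=CC[C@H]1CC=C(C)C1(C)C | starting material
8 | 2-[(1R)-2,2,3-trimethylcyclopent-3-en-1-yl]ethanol | OCC[C@H]1CC=C(C)C1(C)C | intermediate
9 | tert-butyldimethyl{2-[(1R)-2,2,3-trimethylcyclopent-3-en-1-yl]ethoxy}silane | CC(C)(C)[Si](C)(C)OCC[C@H]1CC=C(C)C1(C)C | intermediate
10 | ozonide of 9, 3-[2-(OTBS)ethyl]-1,2,2-trimethyl-6,7,8-trioxabicyclo[3.2.1]octane (diastereomer mixture) | CC12OOC(C[C@H](CCO[Si](C)(C)C(C)(C)C)C1(C)C)O2 | intermediate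
11 | (3S)-3-[2-(OTBS)ethyl]-4,4-dimethyl-5-oxohexanal | O=CC[C@H](CCO[Si](C)(C)C(C)(C)C)C(C)(C)C(C)=O | intermediate
12 | (1-ethoxyethylidene)triphenylphosphorane | CCOC(C)=P(c1ccccc1)(c1ccccc1)c1ccccc1 | intermediate
13 | (4R)-4-[2-(OTBS)ethyl]-7-ethoxy-3,3-dimethyloct-6-en-2-one (E/Z mixture) | CCOC(C)=CC[C@H](CCO[Si](C)(C)C(C)(C)C)C(C)(C)C(C)=O | intermediate
14 | (2E,4E,8R)-8-[2-(OTBS)ethyl]-11-ethoxy-1,1-dimethoxy-3,7,7-trimethyldodeca-2,4,10-trien-6-one | CCOC(C)=CC[C@H](CCO[Si](C)(C)C(C)(C)C)C(C)(C)C(=O)/C=C/C(C)=C/C(OC)OC | intermediate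
15 | (5R,8E,10E)-5-[2-(OTBS)ethyl]-12,12-dimethoxy-6,6,10-trimethyldodeca-8,10-diene-2,7-dione | CC(=O)CC[C@H](CCO[Si](C)(C)C(C)(C)C)C(C)(C)C(=O)/C=C/C(C)=C/C(OC)OC | intermediate
16 | titanium-bound C5,C6-pinacolate of ring A, drawn as a titanium diolate | CC(C)(C)[Si](C)(C)OCC[C@H]1CCC2(C)O[Ti]OC2(/C=C/C(C)=C/C(OC)OC)C1(C)C | intermediate
17 | tert-butyl{2-[(1R)-3-[(1E,3E)-5,5-dimethoxy-3-methylpenta-1,3-dien-1-yl]-2,2,4-trimethylcyclohex-3-en-1-yl]ethoxy}dimethylsilane | CC(C)(C)[Si](C)(C)OCC[C@H]1CCC(C)=C(/C=C/C(C)=C/C(OC)OC)C1(C)C | intermediate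
18 | 2-[(1R)-3-[(1E,3E)-5,5-dimethoxy-3-methylpenta-1,3-dien-1-yl]-2,2,4-trimethylcyclohex-3-en-1-yl]ethanol | OCC[C@H]1CCC(C)=C(/C=C/C(C)=C/C(OC)OC)C1(C)C | intermediate
19 | 2-[(1R)-3-[(1E,3E)-5,5-dimethoxy-3-methylpenta-1,3-dien-1-yl]-2,2,4-trimethylcyclohex-3-en-1-yl]acetaldehyde | O=CC[C@H]1CCC(C)=C(/C=C/C(C)=C/C(OC)OC)C1(C)C | intermediate
20 | (4R)-2-[(1E,3E)-5,5-dimethoxy-3-methylpenta-1,3-dien-1-yl]-1,3,3-trimethyl-4-(3-methylbut-2-en-1-yl)cyclohex-1-ene | CC(C)=CC[C@H]1CCC(C)=C(/C=C/C(C)=C/C(OC)OC)C1(C)C | intermediate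
21 | (2E,4E)-3-methyl-5-[(5R)-2,6,6-trimethyl-5-(3-methylbut-2-en-1-yl)cyclohex-1-en-1-yl]penta-2,4-dienal | CC(C)=CC[C@H]1CCC(C)=C(/C=C/C(C)=C/C=O)C1(C)C | intermediate
22 | (2E,4E)-3-methyl-5-[(5R)-2,6,6-trimethyl-5-(3-methylbut-2-en-1-yl)cyclohex-1-en-1-yl]penta-2,4-dien-1-ol | CC(C)=CC[C@H]1CCC(C)=C(/C=C/C(C)=C/CO)C1(C)C | intermediate
23 | {(2E,4E)-3-methyl-5-[(5R)-2,6,6-trimethyl-5-(3-methylbut-2-en-1-yl)cyclohex-1-en-1-yl]penta-2,4-dien-1-yl}triphenylphosphonium bromide | CC(C)=CC[C@H]1CCC(C)=C(/C=C/C(C)=C/C[P+](c2ccccc2)(c2ccccc2)c2ccccc2)C1(C)C.[Br-] | intermediate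
24 | (2E,4E,6E)-2,7-dimethylocta-2,4,6-trienedial | O=C/C(C)=C/C=C/C=C(C)/C=O | starting material
25 | ylide of 23 | CC(C)=CC[C@H]1CCC(C)=C(/C=C/C(C)=C/C=P(c2ccccc2)(c2ccccc2)c2ccccc2)C1(C)C | intermediate
26 | (2E,4E,6E,8E,10E,12E)-2,7,11-trimethyl-13-[(5R)-2,6,6-trimethyl-5-(3-methylbut-2-en-1-yl)cyclohex-1-en-1-yl]trideca-2,4,6,8,10,12-hexaenal | CC(C)=CC[C@H]1CCC(C)=C(/C=C/C(C)=C/C=C/C(C)=C/C=C/C=C(C)/C=O)C1(C)C | intermediate
27 | (S)-α-campholenic aldehyde, 2-[(1S)-2,2,3-trimethylcyclopent-3-en-1-yl]acetaldehyde | O=CC[C@@H]1CC=C(C)C1(C)C | starting material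
28 | 2-[(1S)-2,2,3-trimethylcyclopent-3-en-1-yl]ethanol | OCC[C@@H]1CC=C(C)C1(C)C | intermediate
29 | tert-butyldimethyl{2-[(1S)-2,2,3-trimethylcyclopent-3-en-1-yl]ethoxy}silane | CC(C)(C)[Si](C)(C)OCC[C@@H]1CC=C(C)C1(C)C | intermediate
30 | ozonide of 29 (enantiomer of 10, diastereomer mixture) | CC12OOC(C[C@@H](CCO[Si](C)(C)C(C)(C)C)C1(C)C)O2 | intermediate
31 | (3R)-3-[2-(OTBS)ethyl]-4,4-dimethyl-5-oxohexanal | O=CC[C@@H](CCO[Si](C)(C)C(C)(C)C)C(C)(C)C(C)=O | intermediate
32 | (4S)-4-[2-(OTBS)ethyl]-7-ethoxy-3,3-dimethyloct-6-en-2-one (E/Z mixture) | CCOC(C)=CC[C@@H](CCO[Si](C)(C)C(C)(C)C)C(C)(C)C(C)=O | intermediate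
33 | (2E,4E,8S)-8-[2-(OTBS)ethyl]-11-ethoxy-1,1-dimethoxy-3,7,7-trimethyldodeca-2,4,10-trien-6-one | CCOC(C)=CC[C@@H](CCO[Si](C)(C)C(C)(C)C)C(C)(C)C(=O)/C=C/C(C)=C/C(OC)OC | intermediate
34 | (5S,8E,10E)-5-[2-(OTBS)ethyl]-12,12-dimethoxy-6,6,10-trimethyldodeca-8,10-diene-2,7-dione | CC(=O)CC[C@@H](CCO[Si](C)(C)C(C)(C)C)C(C)(C)C(=O)/C=C/C(C)=C/C(OC)OC | intermediate
35 | titanium-bound C5',C6'-pinacolate of ring B, drawn as a titanium diolate | CC(C)(C)[Si](C)(C)OCC[C@@H]1CCC2(C)O[Ti]OC2(/C=C/C(C)=C/C(OC)OC)C1(C)C | intermediate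
36 | tert-butyl{2-[(1S)-3-[(1E,3E)-5,5-dimethoxy-3-methylpenta-1,3-dien-1-yl]-2,2,4-trimethylcyclohex-3-en-1-yl]ethoxy}dimethylsilane | CC(C)(C)[Si](C)(C)OCC[C@@H]1CCC(C)=C(/C=C/C(C)=C/C(OC)OC)C1(C)C | intermediate
37 | 2-[(1S)-3-[(1E,3E)-5,5-dimethoxy-3-methylpenta-1,3-dien-1-yl]-2,2,4-trimethylcyclohex-3-en-1-yl]ethanol | OCC[C@@H]1CCC(C)=C(/C=C/C(C)=C/C(OC)OC)C1(C)C | intermediate
38 | (4S)-4-(2-iodoethyl)-2-[(1E,3E)-5,5-dimethoxy-3-methylpenta-1,3-dien-1-yl]-1,3,3-trimethylcyclohex-1-ene | ICC[C@@H]1CCC(C)=C(/C=C/C(C)=C/C(OC)OC)C1(C)C | intermediate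
39 | {2-[(1S)-3-[(1E,3E)-5,5-dimethoxy-3-methylpenta-1,3-dien-1-yl]-2,2,4-trimethylcyclohex-3-en-1-yl]ethyl}triphenylphosphonium iodide | [I-].c1ccc(cc1)[P+](CC[C@@H]1CCC(C)=C(/C=C/C(C)=C/C(OC)OC)C1(C)C)(c1ccccc1)c1ccccc1 | intermediate
40 | 1,3-dihydroxyacetone | O=C(CO)CO | starting material
41 | 1,3-bis(tert-butyldiphenylsilyloxy)propan-2-one | O=C(CO[Si](c1ccccc1)(c1ccccc1)C(C)(C)C)CO[Si](c1ccccc1)(c1ccccc1)C(C)(C)C | intermediate
42 | ylide of 39 | c1ccc(cc1)P(=CC[C@@H]1CCC(C)=C(/C=C/C(C)=C/C(OC)OC)C1(C)C)(c1ccccc1)c1ccccc1 | intermediate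
43 | (4S)-4-{4-(OTBDPS)-3-[(OTBDPS)methyl]but-2-en-1-yl}-2-[(1E,3E)-5,5-dimethoxy-3-methylpenta-1,3-dien-1-yl]-1,3,3-trimethylcyclohex-1-ene | CC(C)(C)[Si](OCC(CO[Si](c1ccccc1)(c1ccccc1)C(C)(C)C)=CC[C@@H]1CCC(C)=C(/C=C/C(C)=C/C(OC)OC)C1(C)C)(c1ccccc1)c1ccccc1 | intermediate
44 | (2E,4E)-5-[(5S)-5-{4-(OTBDPS)-3-[(OTBDPS)methyl]but-2-en-1-yl}-2,6,6-trimethylcyclohex-1-en-1-yl]-3-methylpenta-2,4-dienal | CC(C)(C)[Si](OCC(CO[Si](c1ccccc1)(c1ccccc1)C(C)(C)C)=CC[C@@H]1CCC(C)=C(/C=C/C(C)=C/C=O)C1(C)C)(c1ccccc1)c1ccccc1 | intermediate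
45 | (2E,4E)-5-[(5S)-5-{4-(OTBDPS)-3-[(OTBDPS)methyl]but-2-en-1-yl}-2,6,6-trimethylcyclohex-1-en-1-yl]-3-methylpenta-2,4-dien-1-ol | CC(C)(C)[Si](OCC(CO[Si](c1ccccc1)(c1ccccc1)C(C)(C)C)=CC[C@@H]1CCC(C)=C(/C=C/C(C)=C/CO)C1(C)C)(c1ccccc1)c1ccccc1 | intermediate
46 | {(2E,4E)-5-[(5S)-5-{4-(OTBDPS)-3-[(OTBDPS)methyl]but-2-en-1-yl}-2,6,6-trimethylcyclohex-1-en-1-yl]-3-methylpenta-2,4-dien-1-yl}triphenylphosphonium bromide | CC(C)(C)[Si](OCC(CO[Si](c1ccccc1)(c1ccccc1)C(C)(C)C)=CC[C@@H]1CCC(C)=C(/C=C/C(C)=C/C[P+](c2ccccc2)(c2ccccc2)c2ccccc2)C1(C)C)(c1ccccc1)c1ccccc1.[Br-] | intermediate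
47 | ylide of 46 | CC(C)(C)[Si](OCC(CO[Si](c1ccccc1)(c1ccccc1)C(C)(C)C)=CC[C@@H]1CCC(C)=C(/C=C/C(C)=C/C=P(c2ccccc2)(c2ccccc2)c2ccccc2)C1(C)C)(c1ccccc1)c1ccccc1 | intermediate
48 | (2R,2'S,all-E)-2-(3-methylbut-2-en-1-yl)-2'-{4-(OTBDPS)-3-[(OTBDPS)methyl]but-2-en-1-yl}-β,β-carotene | CC(C)=CC[C@H]1CCC(C)=C(/C=C/C(C)=C/C=C/C(C)=C/C=C/C=C(C)/C=C/C=C(C)/C=C/C2=C(C)CC[C@@H](CC=C(CO[Si](c3ccccc3)(c3ccccc3)C(C)(C)C)CO[Si](c3ccccc3)(c3ccccc3)C(C)(C)C)C2(C)C)C1(C)C | intermediate
49 | (2R,2'S,all-E)-2-(3-methylbut-2-en-1-yl)-2'-[4-hydroxy-3-(hydroxymethyl)but-2-en-1-yl]-β,β-carotene | CC(C)=CC[C@H]1CCC(C)=C(/C=C/C(C)=C/C=C/C(C)=C/C=C/C=C(C)/C=C/C=C(C)/C=C/C2=C(C)CC[C@@H](CC=C(CO)CO)C2(C)C)C1(C)C | target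

**Step count and risks**

Total step count: 34. Longest linear sequence: 16 steps (7 → 26 → 49 through steps 3–5, 7–17, 33 and 34; equally 27 → 46 → 49 through steps 18–27 and 29–34).

Steps 24 and 23 repeat steps 10 and 9 on the mirror-image series and share their risks; the three distinct risks are ranked below.

Step 10 (ring closure). Intermolecular coupling and oligomerisation may outrun cyclisation, electron transfer into the dienone may lead to bonding through C8 or C10 or to over-reduction of the diene, and Lewis-acidic titanium and zinc chlorides may ionise the acetal. The fallback sets out from 15 and comes back at 17, dividing the reductive coupling into a pinacol cyclisation and a separate deoxygenation. SmI2 (divalent samarium) in THF with t-BuOH at −78 °C should couple the two ketyls of 15 to the ring A cis-5,6-diol F1, which is isolated. Heating F1 with 1,1'-thiocarbonyldiimidazole and 4-(dimethylamino)pyridine in toluene should give the cyclic thiocarbonate F2. Corey–Winter fragmentation of F2 with 1,3-dimethyl-2-phenyl-1,3,2-diazaphospholidine at 40 °C should expel carbon dioxide and sulfur and deliver 17.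

Step 9 (unmasking of the C5 ketone). Acetal cleavage may compete with enol ether hydrolysis, leaving a third carbonyl group that would ruin the coupling. The fallback sets out from 13 and comes back at 15, masking C5 by oxidation state instead, so that the last unmasking is a neutral oxidation. Pyridinium p-toluenesulfonate in wet acetone should hydrolyse 13, which has no acetal yet, to the diketone F3. NaBH4 (0.3 equiv) in MeOH at −78 °C should reduce only the unhindered C5 ketone, the C6 ketone being shielded by quaternary C1, to the hydroxy ketone F4 (C5 epimers). Claisen–Schmidt condensation of F4 with 3 under the conditions of step 8 should give the hydroxy dienone F5, and Dess–Martin oxidation with pyridine should then give 15.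

Step 29 (ring B arm olefination). The basic ylide may enolise the α,α'-bis(silyloxy) ketone, with β-loss of silanolate, instead of adding to the carbonyl. The fallback sets out from 37 and comes back at 43, reversing the polarity. Dess–Martin oxidation of 37 with pyridine should give the arm aldehyde F6. Knoevenagel condensation with dimethyl malonate (piperidinium acetate, benzene, reflux with water removal) should give the alkylidene malonate F7. Reduction with i-Bu2AlH in CH2Cl2 at −78 °C should give the allylic diol F8, and TBDPSCl with imidazole in DMF should return 43.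

**Further compounds**

F1 | step 10 | ring A cis-5,6-diol (carotenoid numbering), (5R)-5-[2-(OTBS)ethyl]-1-[(1E,3E)-5,5-dimethoxy-3-methylpenta-1,3-dien-1-yl]-2,6,6-trimethylcyclohexane-1,2-diol with cis hydroxyls, configuration at C1 and C2 not fixed | CC(C)(C)[Si](C)(C)OCC[C@H]1CCC(C)(O)C(O)(/C=C/C(C)=C/C(OC)OC)C1(C)C
F2 | step 10 | cyclic thiocarbonate of F1 | CC(C)(C)[Si](C)(C)OCC[C@H]1CCC2(C)OC(=S)OC2(/C=C/C(C)=C/C(OC)OC)C1(C)C
F3 | step 9 | (5R)-5-[2-(OTBS)ethyl]-6,6-dimethyloctane-2,7-dione | CC(=O)CC[C@H](CCO[Si](C)(C)C(C)(C)C)C(C)(C)C(C)=O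
F4 | step 9 | (4R)-4-[2-(OTBS)ethyl]-7-hydroxy-3,3-dimethyloctan-2-one (C7 epimers) | CC(O)CC[C@H](CCO[Si](C)(C)C(C)(C)C)C(C)(C)C(C)=O
F5 | step 9 | (5R,8E,10E)-5-[2-(OTBS)ethyl]-2-hydroxy-12,12-dimethoxy-6,6,10-trimethyldodeca-8,10-dien-7-one (C2 epimers) | CC(O)CC[C@H](CCO[Si](C)(C)C(C)(C)C)C(C)(C)C(=O)/C=C/C(C)=C/C(OC)OC
F6 | step 29 | 2-[(1S)-3-[(1E,3E)-5,5-dimethoxy-3-methylpenta-1,3-dien-1-yl]-2,2,4-trimethylcyclohex-3-en-1-yl]acetaldehyde | O=CC[C@@H]1CCC(C)=C(/C=C/C(C)=C/C(OC)OC)C1(C)C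
F7 | step 29 | dimethyl 2-{2-[(1S)-3-[(1E,3E)-5,5-dimethoxy-3-methylpenta-1,3-dien-1-yl]-2,2,4-trimethylcyclohex-3-en-1-yl]ethylidene}malonate | COC(=O)C(=CC[C@@H]1CCC(C)=C(/C=C/C(C)=C/C(OC)OC)C1(C)C)C(=O)OC
F8 | step 29 | 2-{2-[(1S)-3-[(1E,3E)-5,5-dimethoxy-3-methylpenta-1,3-dien-1-yl]-2,2,4-trimethylcyclohex-3-en-1-yl]ethylidene}propane-1,3-diol | OCC(CO)=CC[C@@H]1CCC(C)=C(/C=C/C(C)=C/C(OC)OC)C1(C)C
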